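Ring B of the target is taken from (R)-carvone, and the plan rests on closing ring A by forming the C3–C4 bond. The feature exploited is the C3 ketone of ring A standing next to the gem-dimethyl carbon C4: hydrogen-atom transfer to an isopropenyl group turns C4 into a tertiary radical, and addition of that radical to a nitrile carbon gives the ketone. One operation thus creates the second C4 methyl, the C3–C4 bond, the trans-fused ring A and the C3 carbonyl. The precursor is (R)-carvone carrying methyl and 2-cyanoethyl on its α' carbon, cyanoethyl trans to isopropenyl. C11 and the coumarin ether are then placed on C9 by enone transposition and an Ireland–Claisen shift.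

Key step: step 3

Remark on the chemistry: drimane numbering is used for all bicyclic compounds (carvone C1, C2, C3, C4, C5, C6 and the isopropenyl carbon become C9, C8, C7, C6, C5, C10 and C4); with the C10 methyl β and H5 α, the target SMILES places C11 on the α face of C9, anti to the C10 methyl, and the route is built to deliver this 9α side chain.

Step 1
Reactants: 1 (R)-carvone
Product: 3 (5R,6RS)-2,6-dimethyl-5-(prop-1-en-2-yl)cyclohex-2-en-1-one (6-methylcarvone; both C6 epimers), via lithium dienolate 2 (not isolated)
Conditions: LiN(i-Pr)2, THF, −78 °C; MeI, −78 → 0 °C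
Reagents that add atoms: iodomethane, CI
Why: Kinetic deprotonation at the α' methylene by the hindered amide gives the cross-conjugated lithium dienolate, whose C-alkylation with MeI (enolate alkylation) installs the future C10 methyl; the new centre forms as an epimeric mixture, which is irrelevant because it is planarised again in step 2.

Step 2
Reactants: 3 6-methylcarvone; 4 acrylonitrile
Product: 7 3-[(1S,6S)-1,3-dimethyl-2-oxo-6-(prop-1-en-2-yl)cyclohex-3-en-1-yl]propanenitrile, via lithium enolate 5 (not isolated), via lithiated nitrile 6 (not isolated)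
Conditions: LiN(i-Pr)2, THF, −78 °C; acrylonitrile (slow addition), −78 °C; AcOH quench at −78 °C
Reagents that add atoms: none
Why: A second kinetic enolisation at the now tertiary α' carbon followed by Michael addition to acrylonitrile (cyanoethylation) creates the C10 quaternary centre, the acceptor approaching the enolate face opposite the neighbouring isopropenyl group so that cyanoethyl ends up trans and methyl cis to it (1,2-induction from C5).

Step 3
Reactants: 7 3-[(1S,6S)-1,3-dimethyl-2-oxo-6-(prop-1-en-2-yl)cyclohex-3-en-1-yl]propanenitrile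
Product: 9 (5S,10S)-11-nordrim-7-ene-3,9-dione, via C3 imine 8 (not isolated)
Conditions: Fe(acac)3 (30 mol %), PhSiH3, EtOH, 60 °C; then 1 M HCl, THF, rt
Reagents that add atoms: water, O
Why: Fe(acac)3 and PhSiH3 in ethanol generate a trivalent iron hydride that transfers a hydrogen atom to the terminal CH2 of the isopropenyl group (Markovnikov hydrogen-atom transfer), which creates the second C4 methyl and a tertiary C4 radical; this nucleophilic radical adds to the nitrile carbon, the iminyl radical is reduced by divalent iron and protonated by ethanol, and imine 8 is hydrolysed to the C3 ketone on acidic work-up. The closest known reaction type is the iron-hydride-initiated reductive radical cyclization of alkene-tethered nitriles to cyclic ketones. Ring A closes in the 6-exo-dig mode by forming the C3–C4 bond. No new stereocentre is formed, since C4 carries two methyls, and the trans ring fusion follows from the trans arrangement of the C5 and C10 arms fixed in step 2, both of which sit equatorial on ring B. The step needs hydrogen-atom transfer to the 1,1-disubstituted alkene in preference to the C7=C8 enone alkene, which is secured because the latter is trisubstituted, conjugated and electron-poor, and because the C4 radical has no feasible ring size for attack on the enone, so that nitrile capture competes only with slow reduction.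

Step 4
Reactants: 9 (5S,10S)-11-nordrim-7-ene-3,9-dione
Product: 10 3,3-(ethylenedioxy)-11-nordrim-7-en-9-one
Conditions: HOCH2CH2OH, p-TsOH (cat.), benzene, reflux (Dean–Stark)
Reagents that add atoms: ethylene glycol, OCCO
Why: Acid-catalysed dioxolane formation (ketalisation) should take place at the saturated C3 ketone only, because the C9 carbonyl is conjugated and flanked by the quaternary C10 and the methyl-bearing C8; no stereocentre is touched.

Step 5
Reactants: 10 3,3-(ethylenedioxy)-11-nordrim-7-en-9-one
Product: 11 7α,8α-epoxy-3,3-(ethylenedioxy)-11-nordriman-9-one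
Conditions: 30% aq. H2O2, NaOH (cat.), MeOH, 0 °C → rt
Reagents that add atoms: hydrogen peroxide, OO
Why: Nucleophilic (Weitz–Scheffer) epoxidation: hydroperoxide adds to C7 axially from the α face, anti to the axial C10 methyl and on the side of H5 as in the epoxidation of carvone itself, and the enolate closes on the same face to give the 7α,8α-epoxide, the ketal being inert to base.

Step 6
Reactants: 11 7α,8α-epoxy-3,3-(ethylenedioxy)-11-nordriman-9-one
Product: 14 3,3-(ethylenedioxy)-11-nordrim-8-en-7α-ol, via hydrazone 12 (not isolated), via alkenyldiazene 13 (not isolated)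
Conditions: N2H4·H2O, AcOH (cat.), MeOH, 0 °C → rt
Reagents that add atoms: none
Why: Wharton transposition: the C9 hydrazone opens the epoxide to an alkenyl diazene that loses N2, which leaves the C7–O bond untouched (7α-OH retained) and moves the alkene to C8=C9, while the weakly acidic medium spares the ketal.

Step 7
Reactants: 14 3,3-(ethylenedioxy)-11-nordrim-8-en-7α-ol; 15 bromoacetyl bromide
Product: 16 3,3-(ethylenedioxy)-11-nordrim-8-en-7α-yl bromoacetate
Conditions: BrCH2COBr, pyridine, CH2Cl2, 0 °C
Reagents that add atoms: none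
Why: Pyridine-mediated O-acylation of the secondary allylic alcohol by the acyl bromide (esterification) proceeds with retention at C7, since the C7–O bond is not broken.

Step 8
Reactants: 16 3,3-(ethylenedioxy)-11-nordrim-8-en-7α-yl bromoacetate; 17 isofraxidin
Product: 18 3,3-(ethylenedioxy)-11-nordrim-8-en-7α-yl 2-[(6,8-dimethoxy-2-oxo-2H-chromen-7-yl)oxy]acetate
Conditions: K2CO3, acetone, 45 °C
Reagents that add atoms: none
Why: Williamson etherification: the potassium phenoxide of isofraxidin displaces bromide from the activated α-bromo ester by SN2, under conditions in which ester, ketal and lactone should persist.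

Step 9
Reactants: 18 3,3-(ethylenedioxy)-11-nordrim-8-en-7α-yl 2-[(6,8-dimethoxy-2-oxo-2H-chromen-7-yl)oxy]acetate
Product: 22 2-[(6,8-dimethoxy-2-oxo-2H-chromen-7-yl)oxy]-2-[3,3-(ethylenedioxy)-11-nordrim-7-en-9α-yl]acetic acid (both C11 epimers), via lithium enolate 19 (not isolated), via silyl ketene acetal 20 (not isolated), via trimethylsilyl ester 21 (not isolated)
Conditions: Me3SiCl, Et3N, LiN(SiMe3)2, THF, −78 °C → 65 °C; then aq. citric acid
Reagents that add atoms: none
Why: Ireland–Claisen rearrangement: the silyl ketene acetal formed by in-situ silylation of the ester enolate undergoes a suprafacial [3,3] shift that forms the C9–C11 bond on the α face from which the pseudoaxial C7–O bond departs (1,3-chirality transfer sets C9, anti to the C10 methyl) and moves the alkene to C7=C8; the C11 centre forms as a mixture that is erased in step 10, and immediate trapping of the enolate limits its contact with the coumarin.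

Step 10
Reactants: 22 2-[(6,8-dimethoxy-2-oxo-2H-chromen-7-yl)oxy]-2-[3,3-(ethylenedioxy)-11-nordrim-7-en-9α-yl]acetic acid
Product: 24 7-{[3,3-(ethylenedioxy)-9βH-drim-7-en-11-yl]oxy}-6,8-dimethoxy-2H-chromen-2-one, via thiohydroxamate ester 23 (not isolated)
Conditions: N-hydroxypyridine-2-thione, DCC, DMAP (cat.), CH2Cl2, rt, dark; then t-BuSH, visible light, rt
Reagents that add atoms: none
Why: Barton reductive decarboxylation: the thiohydroxamate ester fragments under visible light in a radical chain, CO2 is lost, and the α-aryloxy C11 radical takes a hydrogen atom from t-BuSH faster than it can rearrange, C9 not being involved.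

Step 11
Reactants: 24 7-{[3,3-(ethylenedioxy)-9βH-drim-7-en-11-yl]oxy}-6,8-dimethoxy-2H-chromen-2-one
Product: 25 6,8-dimethoxy-7-{[(1R,4aR,8aS)-2,5,5,8a-tetramethyl-6-oxo-1,4,4a,5,6,7,8,8a-octahydronaphthalen-1-yl]methoxy}-2H-chromen-2-one (CNP0127079.1)
Conditions: PPTS, acetone/H2O, 50 °C
Reagents that add atoms: water, O
Why: Acid-catalysed transketalisation to acetone and water releases the C3 ketone under conditions too mild to isomerise the C7=C8 alkene or to cleave the aryl ether and the lactone.

Compound list

1 | (R)-carvone, (5R)-2-methyl-5-(prop-1-en-2-yl)cyclohex-2-en-1-one | O=C1C(C)=CC[C@@H](C(C)=C)C1 | starting material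
2 | kinetic lithium dienolate of carvone | [Li]OC1=C[C@H](C(C)=C)CC=C1C | intermediate (not isolated)
3 | (5R,6RS)-2,6-dimethyl-5-(prop-1-en-2-yl)cyclohex-2-en-1-one (6-methylcarvone, both C6 epimers) | O=C1C(C)=CC[C@@H](C(C)=C)C1C | intermediate
4 | acrylonitrile | C=CC#N | starting material
5 | lithium enolate of 6-methylcarvone | [Li]OC1=C(C)[C@H](C(C)=C)CC=C1C | intermediate (not isolated)
6 | lithiated nitrile formed by the Michael addition | O=C1C(C)=CC[C@@H](C(C)=C)[C@]1(C)CC([Li])C#N | intermediate (not isolated)
7 | 3-[(1S,6S)-1,3-dimethyl-2-oxo-6-(prop-1-en-2-yl)cyclohex-3-en-1-yl]propanenitrile (cyanoethyl trans, methyl cis to isopropenyl) | O=C1C(C)=CC[C@@H](C(C)=C)[C@]1(C)CCC#N | intermediate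
8 | 3-imino-11-nordrim-7-en-9-one (5α-H, 10β-methyl) | O=C1C(C)=CC[C@H]2C(C)(C)C(=N)CC[C@]12C | intermediate (not isolated)
9 | (5S,10S)-11-nordrim-7-ene-3,9-dione, (4aS,8aS)-2,5,5,8a-tetramethyl-4a,5,8,8a-tetrahydronaphthalene-1,6(4H,7H)-dione | O=C1C(C)=CC[C@H]2C(C)(C)C(=O)CC[C@]12C | intermediate
10 | 3,3-(ethylenedioxy)-11-nordrim-7-en-9-one (5α-H, 10β-methyl) | O=C1C(C)=CC[C@H]2C(C)(C)C3(OCCO3)CC[C@]12C | intermediate
11 | 7α,8α-epoxy-3,3-(ethylenedioxy)-11-nordriman-9-one | O=C1[C@]2(C)O[C@@H]2C[C@H]3C(C)(C)C4(OCCO4)CC[C@]13C | intermediate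
12 | C9 hydrazone of 11 | NN=C1[C@]2(C)O[C@@H]2C[C@H]3C(C)(C)C4(OCCO4)CC[C@]13C | intermediate (not isolated)
13 | 9-diazenyl-3,3-(ethylenedioxy)-11-nordrim-8-en-7α-ol | N=NC1=C(C)[C@H](O)C[C@H]2C(C)(C)C3(OCCO3)CC[C@]12C | intermediate (not isolated)
14 | 3,3-(ethylenedioxy)-11-nordrim-8-en-7α-ol | CC1=C[C@@]2(C)CCC3(OCCO3)C(C)(C)[C@@H]2C[C@H]1O | intermediate
15 | bromoacetyl bromide | BrCC(Br)=O | starting material
16 | 3,3-(ethylenedioxy)-11-nordrim-8-en-7α-yl bromoacetate | CC1=C[C@@]2(C)CCC3(OCCO3)C(C)(C)[C@@H]2C[C@H]1OC(=O)CBr | intermediate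
17 | isofraxidin, 7-hydroxy-6,8-dimethoxy-2H-chromen-2-one | COc1cc2ccc(=O)oc2c(OC)c1O | starting material
18 | 3,3-(ethylenedioxy)-11-nordrim-8-en-7α-yl 2-[(6,8-dimethoxy-2-oxo-2H-chromen-7-yl)oxy]acetate | CC1=C[C@@]2(C)CCC3(OCCO3)C(C)(C)[C@@H]2C[C@H]1OC(=O)COc1c(OC)cc2ccc(=O)oc2c1OC | intermediate
19 | lithium enolate of ester 18 | CC1=C[C@@]2(C)CCC3(OCCO3)C(C)(C)[C@@H]2C[C@H]1OC(O[Li])=COc1c(OC)cc2ccc(=O)oc2c1OC | intermediate (not isolated)
20 | trimethylsilyl ketene acetal of ester 18 | CC1=C[C@@]2(C)CCC3(OCCO3)C(C)(C)[C@@H]2C[C@H]1OC(O[Si](C)(C)C)=COc1c(OC)cc2ccc(=O)oc2c1OC | intermediate (not isolated)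
21 | trimethylsilyl ester of acid 22 | C[Si](C)(C)OC(=O)C(Oc1c(OC)cc2ccc(=O)oc2c1OC)[C@@H]1C(C)=CC[C@H]2C(C)(C)C3(OCCO3)CC[C@]12C | intermediate (not isolated)
22 | 2-[(6,8-dimethoxy-2-oxo-2H-chromen-7-yl)oxy]-2-[3,3-(ethylenedioxy)-11-nordrim-7-en-9α-yl]acetic acid (both C11 epimers) | OC(=O)C(Oc1c(OC)cc2ccc(=O)oc2c1OC)[C@@H]1C(C)=CC[C@H]2C(C)(C)C3(OCCO3)CC[C@]12C | intermediate
23 | 2-thioxopyridin-1(2H)-yl ester of acid 22 (thiohydroxamate ester) | S=c1ccccn1OC(=O)C(Oc1c(OC)cc2ccc(=O)oc2c1OC)[C@@H]1C(C)=CC[C@H]2C(C)(C)C3(OCCO3)CC[C@]12C | intermediate (not isolated)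
24 | 7-{[3,3-(ethylenedioxy)-9βH-drim-7-en-11-yl]oxy}-6,8-dimethoxy-2H-chromen-2-one (C11 on the α face of C9) | COc1cc2ccc(=O)oc2c(OC)c1OC[C@@H]1C(C)=CC[C@H]2C(C)(C)C3(OCCO3)CC[C@]12C | intermediate
25 | 6,8-dimethoxy-7-{[(1R,4aR,8aS)-2,5,5,8a-tetramethyl-6-oxo-1,4,4a,5,6,7,8,8a-octahydronaphthalen-1-yl]methoxy}-2H-chromen-2-one (CNP0127079.1) | COc1cc2ccc(=O)oc2c(OC)c1OC[C@@H]1C(C)=CC[C@H]2C(C)(C)C(=O)CC[C@]12C | target

Total step count: 11 steps.
Longest linear sequence: 11 steps, from (R)-carvone 1 to target 25; acrylonitrile 4, bromoacetyl bromide 15 and isofraxidin 17 enter as purchased.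

Steps most likely to fail

Step 3. The tertiary C4 radical may be reduced before it reaches the nitrile (net hydrogenation of the isopropenyl group), or hydrogen-atom transfer may spread to the enone alkene. The fallback generates the same radical by a tin hydride chain from a halide, so that the choice between the two alkenes is made in a separate polar step. Setting out from 7, Markovnikov addition of HBr (HBr in AcOH, 0 °C) to the isopropenyl group, a reaction long known for carvone itself, should give the tertiary bromide 3-[6-(2-bromopropan-2-yl)-1,3-dimethyl-2-oxocyclohex-3-en-1-yl]propanenitrile F1. Slow addition of Bu3SnH and AIBN in refluxing benzene at high dilution should then let the 6-exo-dig closure onto the nitrile outrun hydrogen transfer, and acidic work-up of imine 8 brings the route back at 9.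

Step 9. The ester enolate or the amide base may attack the coumarin (conjugate or acyl addition) before silylation, or the rearrangement may be too slow at the hindered C9 terminus so that the ketene acetal decomposes. The fallback replaces the [3,3] shift by a [2,3] shift and forms the aryl ether last. Setting out from 14, O-alkylation with ICH2SnBu3 (KH, THF) should give the stannylmethyl ether 3,3-(ethylenedioxy)-7α-[(tributylstannyl)methoxy]-11-nordrim-8-ene F2. Tin–lithium exchange with n-BuLi in THF at −78 °C triggers a Wittig–Still rearrangement that should deliver the hydroxymethyl group suprafacially to the α face of C9 and give the homoallylic alcohol 3,3-(ethylenedioxy)-9βH-drim-7-en-11-ol F3. Mitsunobu etherification of this primary alcohol with isofraxidin 17 (PPh3, DIAD, THF) returns to the route at 24, so that steps 7 to 10 are bypassed.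

Step 6. Hydrazone formation at the C9 carbonyl, which lies between the quaternary C10 and the fully substituted epoxide carbon C8, may be slow, and opening of the epoxide by hydrazine may compete. The fallback opens the epoxide from a C9 radical instead. Setting out from 11, NaBH4 in MeOH at 0 °C should give the epoxy alcohol 7α,8α-epoxy-3,3-(ethylenedioxy)-11-nordriman-9-ol F4, whose C9 configuration is of no consequence. Xanthate formation (NaH, CS2, then MeI, THF) should give the O-(7α,8α-epoxy-3,3-(ethylenedioxy)-11-nordriman-9-yl) S-methyl dithiocarbonate F5. Treatment with Bu3SnH and AIBN in toluene at 90 °C generates the C9 radical, which opens the epoxide by β-scission of the C8–O bond, and the C7 alkoxyl radical takes hydrogen from the stannane, so that the route is rejoined at 14 with the 7α-oxygen unchanged.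

Further compounds

F1 | step 3 | 3-[6-(2-bromopropan-2-yl)-1,3-dimethyl-2-oxocyclohex-3-en-1-yl]propanenitrile (configuration as in 7) | O=C1C(C)=CC[C@@H](C(C)(C)Br)[C@]1(C)CCC#N
F2 | step 9 | 3,3-(ethylenedioxy)-7α-[(tributylstannyl)methoxy]-11-nordrim-8-ene | CC1=C[C@@]2(C)CCC3(OCCO3)C(C)(C)[C@@H]2C[C@H]1OC[Sn](CCCC)(CCCC)CCCC
F3 | step 9 | 3,3-(ethylenedioxy)-9βH-drim-7-en-11-ol (hydroxymethyl on the α face of C9) | OC[C@@H]1C(C)=CC[C@H]2C(C)(C)C3(OCCO3)CC[C@]12C
F4 | step 6 | 7α,8α-epoxy-3,3-(ethylenedioxy)-11-nordriman-9-ol (C9 epimers) | OC1[C@]2(C)O[C@@H]2C[C@H]3C(C)(C)C4(OCCO4)CC[C@]13C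
F5 | step 6 | O-[7α,8α-epoxy-3,3-(ethylenedioxy)-11-nordriman-9-yl] S-methyl dithiocarbonate | CSC(=S)OC1[C@]2(C)O[C@@H]2C[C@H]3C(C)(C)C4(OCCO4)CC[C@]13C
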